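**Plan**

- Retrosynthesis: the nine O–CH3 bonds of a nonamethyl ether are cut first, then the aryl C–O bond between ring A and the oxygen on B1, then the two ring B C–C bonds B3–B4 and B1–B6, and last the two CH2–O bonds of a bis(aryloxy)acetone.
- Enabling feature: central ring B (B1 O–ring A, B2 H, B3 OH, B4 O–ring C, B5 OH, B6 O–ring D) has oxygen at B1, B3 and B5 and the same aryloxy group (rings C and D) at B4 and B6. B4–B5–B6 is therefore a symmetric 1,3-bis(aryloxy)acetone and B1–B2–B3 a malonyl unit.
- Forward: 3,4,5-trimethoxyphenol 1 and 1,3-dichloroacetone 2 give, through monoether 3, ketone 4. Ketone 4 and dimethyl malonate 5 then close ring B, the only ring that is built, through diketo ester 6 to triol 7.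
- Ring A is attached as 2-iodo-1,3,5-trimethoxybenzene 8 at one of the two equivalent outer hydroxyls of 7 to give 9, and ninefold demethylation gives target 10.
- The target has no stereocentre and no double-bond geometry, so no stereocontrol is required.

Key step: step 2

Remark: methyl ethers are the only protecting groups, because 1 and 8 are commercial and all nine methyl groups fall in one operation. The annulation is run under base because electron-rich aryloxyketones are prone to acid-induced benzofuran formation.

**Step 1**
Reactants: 1 3,4,5-trimethoxyphenol; 2 1,3-dichloroacetone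
Product: 4 1,3-bis(3,4,5-trimethoxyphenoxy)propan-2-one, via monoether chloroketone 3 (not isolated)
Conditions: 1 (2.1 equiv), K2CO3 (3 equiv), KI (cat.), acetone, reflux
Reagents that add atoms: none
Why: Twofold Williamson ether synthesis on a highly SN2-reactive α-haloketone, helped by in situ Finkelstein exchange with KI, while the weak base K2CO3 keeps phenoxide and enolate concentrations low so that O-alkylation should outrun condensation of the ketone.

**Step 2**
Reactants: 4 1,3-bis(3,4,5-trimethoxyphenoxy)propan-2-one; 5 dimethyl malonate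
Product: 7 2,4-bis(3,4,5-trimethoxyphenoxy)benzene-1,3,5-triol, via open-chain diketo ester 6 (not isolated)
Conditions: 5 (3 equiv), NaOMe (5 equiv), MeOH, reflux, 4 added slowly in THF; then toluene, MeOH distilled off, 110 °C, Ar; aq. HCl
Reagents that add atoms: none
Why: Proposed new method: methoxide reversibly forms the enolate of 4 at one aryloxymethylene (B4), which attacks an ester carbonyl of 5 and expels methoxide to forge B3–B4, giving 6 as its stabilised diketonate; proton transfer then exposes the carbanion at the second aryloxymethylene (B6), which adds to the remaining ester and closes ring B through B1–B6 with loss of methoxide, and the cyclohexane-1,3,5-trione so formed is at once the phenolate of 7, an aromatic and irreversible sink. The closest known reaction type is the [3+3] Claisen–Dieckmann synthesis of phloroglucinols from acetone-1,3-dicarboxylates and malonic esters, together with the Dieckmann-type closure of a simple ketone enolate onto a malonate ester in the dimedone synthesis; new here is a bis-nucleophile activated only by its ketone and two aryloxy groups. Ring B closes by a 6-(enolendo)-exo-trig acyl substitution, which is stereoelectronically favoured. No stereocentre is formed. The step needs cross-acylation to beat self-aldolisation of 4 and C-acylation to beat O-acylation in the ring closure: slow addition of 4 to excess malonate and methoxide keeps free ketone dilute and aldol addition is reversible, while O-acylation is reversed by methoxide and only the carbon closure is removed from the equilibrium by aromatisation. Regiochemistry needs no control, because the two methylenes of 4 are equivalent and either order of bond formation should give the same ring B with equivalent hydroxyls at B1 and B3.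

**Step 3**
Reactants: 7 2,4-bis(3,4,5-trimethoxyphenoxy)benzene-1,3,5-triol; 8 2-iodo-1,3,5-trimethoxybenzene
Product: 9 5-(2,4,6-trimethoxyphenoxy)-2,4-bis(3,4,5-trimethoxyphenoxy)benzene-1,3-diol
Conditions: 7 (2.5 equiv, excess recovered), 8 (1 equiv), CuI (10 mol %), picolinic acid (20 mol %), K3PO4 (2 equiv), DMSO, 90 °C, Ar
Reagents that add atoms: none
Why: Ullmann-type copper-catalysed C–O coupling under picolinate ligation, which tolerates ortho substituents on both partners; the two outer hydroxyls of 7 (B1, B3) are equivalent and flanked by only one aryloxy group, the B5 hydroxyl is shielded by two, and the excess of 7 should suppress a second arylation.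

**Step 4**
Reactants: 9 5-(2,4,6-trimethoxyphenoxy)-2,4-bis(3,4,5-trimethoxyphenoxy)benzene-1,3-diol
Product: 10 5-(2,4,6-trihydroxyphenoxy)-2,4-bis(3,4,5-trihydroxyphenoxy)benzene-1,3-diol (CNP0304743.0)
Conditions: BBr3 (excess), CH2Cl2, −78 °C to rt, Ar; then H2O, 0 °C
Reagents that add atoms: none
Why: Lewis-acid ether cleavage in which BBr3 binds each methoxy oxygen and bromide removes the methyl group by SN2 attack, whereas the three diaryl ether linkages offer no sp3 carbon and should survive, and acidic aqueous hydrolysis of the boron–oxygen bonds frees the eleven hydroxyls without exposing the pyrogallol-type rings C and D to base or oxidant.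

**Compound list**

1 | 3,4,5-trimethoxyphenol | COc1cc(O)cc(OC)c1OC | starting material
2 | 1,3-dichloroacetone | ClCC(=O)CCl | starting material
3 | 1-chloro-3-(3,4,5-trimethoxyphenoxy)propan-2-one | COc1cc(OCC(=O)CCl)cc(OC)c1OC | intermediate (not isolated)
4 | 1,3-bis(3,4,5-trimethoxyphenoxy)propan-2-one | COc1cc(OCC(=O)COc2cc(OC)c(OC)c(OC)c2)cc(OC)c1OC | intermediate
5 | dimethyl malonate | COC(=O)CC(=O)OC | starting material
6 | methyl 3,5-dioxo-4,6-bis(3,4,5-trimethoxyphenoxy)hexanoate (racemic, enolisable at C4) | COC(=O)CC(=O)C(Oc1cc(OC)c(OC)c(OC)c1)C(=O)COc1cc(OC)c(OC)c(OC)c1 | intermediate (not isolated)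
7 | 2,4-bis(3,4,5-trimethoxyphenoxy)benzene-1,3,5-triol | COc1cc(Oc2c(O)cc(O)c(Oc3cc(OC)c(OC)c(OC)c3)c2O)cc(OC)c1OC | intermediate
8 | 2-iodo-1,3,5-trimethoxybenzene | COc1cc(OC)c(I)c(OC)c1 | starting material
9 | 5-(2,4,6-trimethoxyphenoxy)-2,4-bis(3,4,5-trimethoxyphenoxy)benzene-1,3-diol | COc1cc(OC)c(Oc2cc(O)c(Oc3cc(OC)c(OC)c(OC)c3)c(O)c2Oc2cc(OC)c(OC)c(OC)c2)c(OC)c1 | intermediate
10 | 5-(2,4,6-trihydroxyphenoxy)-2,4-bis(3,4,5-trihydroxyphenoxy)benzene-1,3-diol | Oc1cc(O)c(Oc2cc(O)c(Oc3cc(O)c(O)c(O)c3)c(O)c2Oc2cc(O)c(O)c(O)c2)c(O)c1 | target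

**Step count**

Total steps: 4. Longest linear sequence: 4 steps (1 and 2 to 10).

**Steps most likely to fail**

Step 2. The ketone may self-condense by aldol addition and dehydration before it is acylated. The second, ring-closing C-acylation may also stall, because the needed carbanion at B6 is only a minor tautomer of the polyanion, and hot methoxide may fragment the open-chain intermediate by retro-Claisen cleavage. The fallback uses known chemistry only, sets out from 1 and comes back at 7, and takes ring B from a preformed benzene ring instead of building it. 1,3,5-Tris(benzyloxy)benzene F1 is dibrominated (NBS, 2 equiv, MeCN, 0 °C; electrophilic aromatic substitution) to 1,3,5-tris(benzyloxy)-2,4-dibromobenzene F2. A twofold Ullmann ether coupling of F2 with 1 (CuI, N,N-dimethylglycine, Cs2CO3, dioxane, 110 °C) should give 1,3,5-tris(benzyloxy)-2,4-bis(3,4,5-trimethoxyphenoxy)benzene F3. Hydrogenolysis (H2, Pd/C, EtOAc–MeOH) then removes the three benzyl groups, leaves methyl and diaryl ethers alone, and delivers 7.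

Step 3. Coupling of two ortho-substituted, electron-rich partners may be slow, so that reduction of the iodide, a second arylation at the other outer hydroxyl, or copper-promoted oxidative degradation of the polyphenolate takes over. The fallback sets out from 7 and comes back at 10, and replaces copper catalysis by nucleophilic aromatic substitution on an aldehyde-activated ring A precursor. Triol 7 (in excess) and 4-fluoro-3,5-dimethoxybenzaldehyde F4 (K2CO3, DMSO, 100 °C) should give 4-[3,5-dihydroxy-2,4-bis(3,4,5-trimethoxyphenoxy)phenoxy]-3,5-dimethoxybenzaldehyde F5. Acetylation (Ac2O, pyridine) protects the two phenols as 4-[3,5-diacetoxy-2,4-bis(3,4,5-trimethoxyphenoxy)phenoxy]-3,5-dimethoxybenzaldehyde F6. Baeyer–Villiger oxidation (mCPBA, CH2Cl2) converts the formyl group into 4-[3,5-diacetoxy-2,4-bis(3,4,5-trimethoxyphenoxy)phenoxy]-3,5-dimethoxyphenyl formate F7, which is not isolated. Methanolysis (K2CO3 cat., MeOH) cleaves formate and acetates to 5-(4-hydroxy-2,6-dimethoxyphenoxy)-2,4-bis(3,4,5-trimethoxyphenoxy)benzene-1,3-diol F8. BBr3 under the conditions of step 4 then removes the eight methyl groups and gives 10.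

Step 1. Base may trigger self-condensation or Favorskii-type rearrangement of the dihaloketone, and the electron-rich phenoxide may alkylate on carbon, so that the double O-alkylation is eroded. The fallback sets out from 1 and comes back at 4, and moves the substitution to the alcohol oxidation level. Phenol 1 (2 equiv) and racemic epichlorohydrin F9 (K2CO3, EtOH, reflux; chloride displacement and epoxide opening) should give 1,3-bis(3,4,5-trimethoxyphenoxy)propan-2-ol F10. Dess–Martin periodinane (CH2Cl2, NaHCO3, rt) then oxidises the secondary alcohol to 4.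

**Further compounds**

F1 | step 2 | 1,3,5-tris(benzyloxy)benzene | C(Oc1cc(OCc2ccccc2)cc(OCc2ccccc2)c1)c1ccccc1
F2 | step 2 | 1,3,5-tris(benzyloxy)-2,4-dibromobenzene | Brc1c(OCc2ccccc2)cc(OCc2ccccc2)c(Br)c1OCc1ccccc1
F3 | step 2 | 1,3,5-tris(benzyloxy)-2,4-bis(3,4,5-trimethoxyphenoxy)benzene | COc1cc(Oc2c(OCc3ccccc3)cc(OCc3ccccc3)c(Oc3cc(OC)c(OC)c(OC)c3)c2OCc2ccccc2)cc(OC)c1OC
F4 | step 3 | 4-fluoro-3,5-dimethoxybenzaldehyde | COc1cc(C=O)cc(OC)c1F
F5 | step 3 | 4-[3,5-dihydroxy-2,4-bis(3,4,5-trimethoxyphenoxy)phenoxy]-3,5-dimethoxybenzaldehyde | COc1cc(C=O)cc(OC)c1Oc1cc(O)c(Oc2cc(OC)c(OC)c(OC)c2)c(O)c1Oc1cc(OC)c(OC)c(OC)c1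
F6 | step 3 | 4-[3,5-diacetoxy-2,4-bis(3,4,5-trimethoxyphenoxy)phenoxy]-3,5-dimethoxybenzaldehyde | COc1cc(C=O)cc(OC)c1Oc1cc(OC(C)=O)c(Oc2cc(OC)c(OC)c(OC)c2)c(OC(C)=O)c1Oc1cc(OC)c(OC)c(OC)c1
F7 | step 3 | 4-[3,5-diacetoxy-2,4-bis(3,4,5-trimethoxyphenoxy)phenoxy]-3,5-dimethoxyphenyl formate | COc1cc(OC=O)cc(OC)c1Oc1cc(OC(C)=O)c(Oc2cc(OC)c(OC)c(OC)c2)c(OC(C)=O)c1Oc1cc(OC)c(OC)c(OC)c1
F8 | step 3 | 5-(4-hydroxy-2,6-dimethoxyphenoxy)-2,4-bis(3,4,5-trimethoxyphenoxy)benzene-1,3-diol | COc1cc(O)cc(OC)c1Oc1cc(O)c(Oc2cc(OC)c(OC)c(OC)c2)c(O)c1Oc1cc(OC)c(OC)c(OC)c1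
F9 | step 1 | epichlorohydrin (racemic) | ClCC1CO1
F10 | step 1 | 1,3-bis(3,4,5-trimethoxyphenoxy)propan-2-ol | COc1cc(OCC(O)COc2cc(OC)c(OC)c(OC)c2)cc(OC)c1OC
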